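**Plan**
1. Retrosynthesis: the thirteen hydroxyls are masked as methyl ethers. The first cut is the diaryl ether bond between the oxygen on C1 of ring C and C6 of ring B. Next are the two biaryl bonds C3(ring C)–ring D and C5(ring C)–ring E, and in the other half the ether bond between ring A and the oxygen on C1 of ring B.
2. Enabling feature: ring C is hexasubstituted, and its C4 oxygen lies between C3 and C5, the carbons that carry the identical rings D and E, with the C1 oxygen para to it. A ring C phenol that is free at O4, benzylated at O1 and methylated at O2 and O6 therefore has exactly two C–H bonds, both ortho to the free hydroxyl.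
3. Forward, ring C half: syringaldehyde → benzyl ether → Baeyer–Villiger phenol → one anodic electrolysis with 1,3,5-trimethoxybenzene that forms both biaryl bonds → O-methylation → hydrogenolysis.
4. Forward, ring A–ring B half: 5-bromovanillin → Chan–Lam arylation → Baeyer–Villiger phenol → O-methylation. A CuI-catalysed etherification joins the halves and BBr3 frees all thirteen phenols.
5. No ring is built, since all five benzene rings are bought. There is no stereochemistry to set: the target has no stereocentre, and the two biaryl axes are not stereogenic because rings D and E are symmetric about them.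

Key step: step 3

Remark on the chemistry: besides syringaldehyde, benzyl bromide and 1,3,5-trimethoxybenzene, 5-bromovanillin and (3,5-dimethoxyphenyl)boronic acid are taken as catalogue compounds. HFIP is 1,1,1,3,3,3-hexafluoropropan-2-ol and mCPBA is 3-chloroperoxybenzoic acid.

**Route**

Step 1
Reactants: 1 syringaldehyde (4-hydroxy-3,5-dimethoxybenzaldehyde); 2 benzyl bromide
Product: 3 4-(benzyloxy)-3,5-dimethoxybenzaldehyde
Conditions: K2CO3, DMF, 60 °C
Reagents that add atoms: none
Why: Williamson ether synthesis, in which the phenoxide (acidified by the para formyl group) displaces bromide from the benzylic carbon while the aldehyde is inert to carbonate.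

Step 2
Reactants: 3 4-(benzyloxy)-3,5-dimethoxybenzaldehyde
Product: 5 4-(benzyloxy)-3,5-dimethoxyphenol, via aryl formate 4 (not isolated)
Conditions: mCPBA, CH2Cl2, 0 °C to rt; then K2CO3 (cat.), MeOH, rt
Reagents that add atoms: 3-chloroperoxybenzoic acid (mCPBA), OOC(=O)c1cccc(Cl)c1
Why: Baeyer–Villiger (Dakin-type) oxidation, in which the electron-rich trialkoxyaryl group migrates in the Criegee adduct in preference to hydride, and the resulting formate is cleaved by carbonate-catalysed methanolysis without touching the benzyl or methyl ethers.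

Step 3
Reactants: 5 4-(benzyloxy)-3,5-dimethoxyphenol; 6 1,3,5-trimethoxybenzene (about 8 equiv, excess recovered)
Product: 8 4-(benzyloxy)-3,5-dimethoxy-2,6-bis(2,4,6-trimethoxyphenyl)phenol, via mono-arylated phenol 7 (not isolated)
Conditions: undivided cell, boron-doped diamond anode and cathode, Bu3NMe(+) MeOSO3(−) (0.09 M), dry HFIP without methanol, 50 °C, constant current (about 3–5 mA cm−2), about 4.5 F per mol of 5
Reagents that add atoms: none
Why: The trialkoxyphenol 5 has the lowest oxidation potential in the cell and is converted at the anode into an HFIP-solvated phenoxyl radical (after further electron loss a phenoxonium ion), whose ortho carbon is attacked by the strongly nucleophilic arene 6; loss of the second electron and a proton restores aromaticity to give 7, which re-enters the same cycle at its remaining ortho C–H to give 8 while the released protons are reduced to H2 at the cathode. The closest known reaction type is the anodic dehydrogenative phenol–arene cross-coupling at boron-doped diamond in fluorinated alcohols, run here twice in succession on one phenol. No ring is closed and no stereocentre arises, and the two new biaryl axes are not stereogenic because each 2,4,6-trimethoxyphenyl ring is symmetric about its axis. The step needs cross-coupling in preference to homo-coupling of 5, C–C in preference to C–O bond formation and survival of the benzyloxy group para to the hydroxyl; these should be secured by the lower oxidation potential of 5 relative to 6, by the large excess of 6, by the blocked para position, and by dry, methanol-free HFIP, which offers no nucleophile that could turn a phenoxonium ion into a quinone ketal. The connectivity cannot go astray, because 5 and 7 offer only ortho C–H positions on the phenol ring and 6 has three equivalent C–H positions. Further arylation on the attached trimethoxyphenyl rings should be held back by their steric shielding and by the statistical excess of free 6.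

Step 4
Reactants: 8 4-(benzyloxy)-3,5-dimethoxy-2,6-bis(2,4,6-trimethoxyphenyl)phenol
Product: 9 2-(benzyloxy)-1,3,5-trimethoxy-4,6-bis(2,4,6-trimethoxyphenyl)benzene
Conditions: MeI, K2CO3, DMF, 50 °C
Reagents that add atoms: iodomethane, CI
Why: Williamson O-methylation, in which the small electrophile reaches the phenoxide between the two twisted aryl rings; capping this oxygen avoids an oxidation-prone hydroquinone in step 5 and a second nucleophile in step 9.

Step 5
Reactants: 9 2-(benzyloxy)-1,3,5-trimethoxy-4,6-bis(2,4,6-trimethoxyphenyl)benzene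
Product: 10 2,4,6-trimethoxy-3,5-bis(2,4,6-trimethoxyphenyl)phenol
Conditions: H2 (1 atm), 10% Pd/C, EtOAc/MeOH, rt
Reagents that add atoms: none
Why: Catalytic hydrogenolysis cleaves only the benzylic C–O bond, since aryl methyl ethers and biaryl bonds are inert on palladium under these conditions, so the ring C oxygen destined for ring B is set free.

Step 6
Reactants: 11 5-bromovanillin (3-bromo-4-hydroxy-5-methoxybenzaldehyde); 12 (3,5-dimethoxyphenyl)boronic acid (2 equiv)
Product: 13 3-bromo-4-(3,5-dimethoxyphenoxy)-5-methoxybenzaldehyde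
Conditions: Cu(OAc)2 (0.5 equiv), pyridine, 4 Å MS, CH2Cl2, O2 (1 atm), rt
Reagents that add atoms: none
Why: Chan–Lam oxidative C–O coupling (aryl transfer from boron to a divalent copper phenoxide, oxidation to trivalent copper, reductive elimination, reoxidation of copper by O2) runs at room temperature, so the C–Br bond and the aldehyde stay intact, and phenols with two ortho substituents including an ortho halogen are established partners.

Step 7
Reactants: 13 3-bromo-4-(3,5-dimethoxyphenoxy)-5-methoxybenzaldehyde
Product: 15 3-bromo-4-(3,5-dimethoxyphenoxy)-5-methoxyphenol, via aryl formate 14 (not isolated)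
Conditions: mCPBA, CH2Cl2, 0 °C to rt; then K2CO3 (cat.), MeOH, rt
Reagents that add atoms: 3-chloroperoxybenzoic acid (mCPBA), OOC(=O)c1cccc(Cl)c1
Why: Baeyer–Villiger oxidation, in which the para aryloxy group makes the aryl ring the migrating group and the aryl bromide and diaryl ether are inert to the peracid; methanolysis of the formate then gives the phenol.

Step 8
Reactants: 15 3-bromo-4-(3,5-dimethoxyphenoxy)-5-methoxyphenol
Product: 16 1-bromo-2-(3,5-dimethoxyphenoxy)-3,5-dimethoxybenzene
Conditions: MeI, K2CO3, acetone, reflux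
Reagents that add atoms: iodomethane, CI
Why: Williamson O-methylation of an unhindered phenol, which completes the protected ring A–ring B fragment with bromine at C6 of ring B.

Step 9
Reactants: 10 2,4,6-trimethoxy-3,5-bis(2,4,6-trimethoxyphenyl)phenol; 16 1-bromo-2-(3,5-dimethoxyphenoxy)-3,5-dimethoxybenzene (1.3 equiv)
Product: 17 1-[2-(3,5-dimethoxyphenoxy)-3,5-dimethoxyphenoxy]-2,4,6-trimethoxy-3,5-bis(2,4,6-trimethoxyphenyl)benzene
Conditions: CuI (20 mol %), picolinic acid (40 mol %), K3PO4, DMSO, 110 °C, argon
Reagents that add atoms: none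
Why: Ullmann diaryl ether synthesis, in which a picolinate-ligated monovalent copper phenoxide activates the C–Br bond; this ligand system is known for doubly ortho-substituted phenols with ortho-substituted aryl halides, and the two methoxy groups of ring B are meta to bromine and so do not deactivate the C–Br bond by resonance.

Step 10
Reactants: 17 1-[2-(3,5-dimethoxyphenoxy)-3,5-dimethoxyphenoxy]-2,4,6-trimethoxy-3,5-bis(2,4,6-trimethoxyphenyl)benzene
Product: 18 CNP0228669.0, 1-[2-(3,5-dihydroxyphenoxy)-3,5-dihydroxyphenoxy]-3,5-bis(2,4,6-trihydroxyphenyl)benzene-2,4,6-triol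
Conditions: BBr3 (large excess), CH2Cl2, −78 °C to rt; then H2O, 0 °C; purification under argon (Sephadex LH-20 or reversed phase)
Reagents that add atoms: none
Why: Lewis-acid cleavage of aryl methyl ethers by BBr3 (boron coordinates the ether oxygen and bromide attacks the methyl carbon) should remove all thirteen methyl groups, while the diaryl ether and biaryl bonds offer no sp3 carbon for attack and survive; hydrolysis of the aryl borates then releases the phenols.

**Compound list**
1 | syringaldehyde (4-hydroxy-3,5-dimethoxybenzaldehyde) | COc1cc(C=O)cc(OC)c1O | starting material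
2 | benzyl bromide | BrCc1ccccc1 | starting material
3 | 4-(benzyloxy)-3,5-dimethoxybenzaldehyde | COc1cc(C=O)cc(OC)c1OCc1ccccc1 | intermediate
4 | 4-(benzyloxy)-3,5-dimethoxyphenyl formate | COc1cc(OC=O)cc(OC)c1OCc1ccccc1 | intermediate (not isolated)
5 | 4-(benzyloxy)-3,5-dimethoxyphenol | COc1cc(O)cc(OC)c1OCc1ccccc1 | intermediate
6 | 1,3,5-trimethoxybenzene | COc1cc(OC)cc(OC)c1 | starting material
7 | 4-(benzyloxy)-3,5-dimethoxy-2-(2,4,6-trimethoxyphenyl)phenol | COc1cc(OC)cc(OC)c1-c1c(O)cc(OC)c(OCc2ccccc2)c1OC | intermediate (not isolated)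
8 | 4-(benzyloxy)-3,5-dimethoxy-2,6-bis(2,4,6-trimethoxyphenyl)phenol | COc1cc(OC)cc(OC)c1-c1c(O)c(-c2c(OC)cc(OC)cc2OC)c(OC)c(OCc2ccccc2)c1OC | intermediate
9 | 2-(benzyloxy)-1,3,5-trimethoxy-4,6-bis(2,4,6-trimethoxyphenyl)benzene | COc1cc(OC)cc(OC)c1-c1c(OC)c(-c2c(OC)cc(OC)cc2OC)c(OC)c(OCc2ccccc2)c1OC | intermediate
10 | 2,4,6-trimethoxy-3,5-bis(2,4,6-trimethoxyphenyl)phenol | COc1cc(OC)cc(OC)c1-c1c(OC)c(-c2c(OC)cc(OC)cc2OC)c(OC)c(O)c1OC | intermediate
11 | 5-bromovanillin (3-bromo-4-hydroxy-5-methoxybenzaldehyde) | COc1cc(C=O)cc(Br)c1O | starting material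
12 | (3,5-dimethoxyphenyl)boronic acid | COc1cc(OC)cc(B(O)O)c1 | starting material
13 | 3-bromo-4-(3,5-dimethoxyphenoxy)-5-methoxybenzaldehyde | COc1cc(OC)cc(Oc2c(Br)cc(C=O)cc2OC)c1 | intermediate
14 | 3-bromo-4-(3,5-dimethoxyphenoxy)-5-methoxyphenyl formate | COc1cc(OC)cc(Oc2c(Br)cc(OC=O)cc2OC)c1 | intermediate (not isolated)
15 | 3-bromo-4-(3,5-dimethoxyphenoxy)-5-methoxyphenol | COc1cc(OC)cc(Oc2c(Br)cc(O)cc2OC)c1 | intermediate
16 | 1-bromo-2-(3,5-dimethoxyphenoxy)-3,5-dimethoxybenzene | COc1cc(OC)cc(Oc2c(Br)cc(OC)cc2OC)c1 | intermediate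
17 | 1-[2-(3,5-dimethoxyphenoxy)-3,5-dimethoxyphenoxy]-2,4,6-trimethoxy-3,5-bis(2,4,6-trimethoxyphenyl)benzene (tridecamethyl ether of the target) | COc1cc(OC)cc(Oc2c(OC)cc(OC)cc2Oc2c(OC)c(-c3c(OC)cc(OC)cc3OC)c(OC)c(-c3c(OC)cc(OC)cc3OC)c2OC)c1 | intermediate
18 | CNP0228669.0, 1-[2-(3,5-dihydroxyphenoxy)-3,5-dihydroxyphenoxy]-3,5-bis(2,4,6-trihydroxyphenyl)benzene-2,4,6-triol | Oc1cc(O)cc(Oc2c(O)cc(O)cc2Oc2c(O)c(-c3c(O)cc(O)cc3O)c(O)c(-c3c(O)cc(O)cc3O)c2O)c1 | target

**Count and risks**
Total steps: 10. Longest linear sequence: 7 (steps 1, 2, 3, 4, 5, 9, 10); steps 6–8 form the second branch.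

Steps most likely to fail:

Step 3. What may go wrong: two-electron over-oxidation of the para-benzyloxyphenol with loss of the benzyl group as a quinone forms, oxidative homo-coupling of 5, or stalling at 7 because the second, tetra-ortho-substituted biaryl bond forms slowly. Fallback (halogenation and cross-coupling in place of C–H/C–H coupling): starting from 5, O-methylation (MeI, K2CO3, DMF) would give 2-(benzyloxy)-1,3,5-trimethoxybenzene F1. Its only two ring C–H positions would then be brominated with N-bromosuccinimide (2.1 equiv, MeCN, 0 °C to rt, dark) to give 2-(benzyloxy)-4,6-dibromo-1,3,5-trimethoxybenzene F2. A twofold Suzuki–Miyaura coupling with (2,4,6-trimethoxyphenyl)boronic acid (Pd(OAc)2, SPhos = 2-dicyclohexylphosphino-2',6'-dimethoxybiphenyl, K3PO4, toluene/H2O, 100 °C) would pass through 2-(benzyloxy)-4-bromo-1,3,5-trimethoxy-6-(2,4,6-trimethoxyphenyl)benzene F3 (not isolated) and deliver 9. The route is re-entered at 9 and step 4 falls away.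

Step 9. What may go wrong: sluggish C–O bond formation between the doubly ortho-methoxylated, buttressed phenoxide and the ortho-aryloxy aryl bromide, so that reductive debromination of 16 and oxidative decomposition of the phenoxide take over. Fallback (nucleophilic aromatic substitution first, ring A attached afterwards): starting from 10, substitution of fluoride in 2-fluoro-4,6-dimethoxybenzaldehyde (Cs2CO3, DMSO, 110 °C), which is activated by the ortho formyl group, would give 2,4-dimethoxy-6-[2,4,6-trimethoxy-3,5-bis(2,4,6-trimethoxyphenyl)phenoxy]benzaldehyde F4. Baeyer–Villiger oxidation (mCPBA, CH2Cl2, 0 °C) would give 2,4-dimethoxy-6-[2,4,6-trimethoxy-3,5-bis(2,4,6-trimethoxyphenyl)phenoxy]phenyl formate F5 (not isolated), and methanolysis (K2CO3 cat., MeOH) would give 2,4-dimethoxy-6-[2,4,6-trimethoxy-3,5-bis(2,4,6-trimethoxyphenyl)phenoxy]phenol F6. Chan–Lam coupling of F6 with boronic acid 12 (Cu(OAc)2, pyridine, O2, CH2Cl2, rt) would give 17, where the route is rejoined.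

Step 10. What may go wrong: incomplete cleavage of the thirteen methyl ethers (the ring C methoxy groups flanked by aryl rings should be the slowest), and air oxidation or irreversible adsorption of the free polyphenol during purification. Fallback (purification through a protected derivative): starting from 17, the crude product of the BBr3 reaction would be acetylated without purification (Ac2O, pyridine, DMAP cat., rt) to the tridecaacetate of 18 F7. This ester should be stable to air and silica gel and separable from under-demethylated material. Acid-catalysed methanolysis (HCl cat. in MeOH, rt, argon) would then release 18.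

**Further compounds**
F1 | step 3 | 2-(benzyloxy)-1,3,5-trimethoxybenzene | COc1cc(OC)c(OCc2ccccc2)c(OC)c1
F2 | step 3 | 2-(benzyloxy)-4,6-dibromo-1,3,5-trimethoxybenzene | COc1c(Br)c(OC)c(OCc2ccccc2)c(OC)c1Br
F3 | step 3 | 2-(benzyloxy)-4-bromo-1,3,5-trimethoxy-6-(2,4,6-trimethoxyphenyl)benzene | COc1cc(OC)cc(OC)c1-c1c(OC)c(Br)c(OC)c(OCc2ccccc2)c1OC
F4 | step 9 | 2,4-dimethoxy-6-[2,4,6-trimethoxy-3,5-bis(2,4,6-trimethoxyphenyl)phenoxy]benzaldehyde | O=Cc1c(OC)cc(OC)cc1Oc1c(OC)c(-c2c(OC)cc(OC)cc2OC)c(OC)c(-c2c(OC)cc(OC)cc2OC)c1OC
F5 | step 9 | 2,4-dimethoxy-6-[2,4,6-trimethoxy-3,5-bis(2,4,6-trimethoxyphenyl)phenoxy]phenyl formate | O=COc1c(OC)cc(OC)cc1Oc1c(OC)c(-c2c(OC)cc(OC)cc2OC)c(OC)c(-c2c(OC)cc(OC)cc2OC)c1OC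
F6 | step 9 | 2,4-dimethoxy-6-[2,4,6-trimethoxy-3,5-bis(2,4,6-trimethoxyphenyl)phenoxy]phenol | Oc1c(OC)cc(OC)cc1Oc1c(OC)c(-c2c(OC)cc(OC)cc2OC)c(OC)c(-c2c(OC)cc(OC)cc2OC)c1OC
F7 | step 10 | tridecaacetate of 18 | CC(=O)Oc1cc(OC(C)=O)cc(Oc2c(OC(C)=O)cc(OC(C)=O)cc2Oc2c(OC(C)=O)c(-c3c(OC(C)=O)cc(OC(C)=O)cc3OC(C)=O)c(OC(C)=O)c(-c3c(OC(C)=O)cc(OC(C)=O)cc3OC(C)=O)c2OC(C)=O)c1
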